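The question before repeating this run is how much product stands at 25 s, and which doubling raises it more.

    intermediate → decomposed reagent (k1 = 0.21 s⁻¹)
    intermediate → product (k2 = 0.081 s⁻¹)
    substrate + partner ⇌ intermediate (K3 = 2.2 M⁻¹, k3 = 0.28 M⁻¹ s⁻¹)
    gas ⇌ partner, rate k4*(csat - [partner]) (k4 = 0.19 s⁻¹, csat = 200 mM)

substrate 1.5 M; gas 200 mM (held); time 25 s

- how much product there is at 25 s, in percent of the substrate charged
- the change that raises the amount of product at 25 s, in percent of the substrate charged most ("none" if none brings more than 2 percentage points) (winter / midnight / none)
- amount of product at 25 s, in percent of the substrate charged, after winter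

- at the start none of partner is dissolved
- run time (flask): 25 s

I drew the curve by hand first. Partner started at zero and climbed at 0.0380 M s⁻¹, so product began flat. Of the intermediate formed, a fraction 0.696 went onward rather than back, which makes uptake a pseudo-first-order loss of partner with constant f·k3·c(substrate). I carried the handover concentration c_X, the substrate level at which that constant equals the transfer coefficient: 0.975 M. Where transfer and uptake cross, c(partner) = csat/(1 + c(substrate)/c_X).

The charge of 1.5 M stood above c_X, so the uptake constant of 0.292 s⁻¹ was larger than the transfer coefficient of 0.19 s⁻¹, but by a factor of 1.54, so the two legs were of like size and I took them to share control. Partner ran towards 0.0788 M, with a net flow of 0.0230 M s⁻¹. The knee came after a lag of 5.10 s, the two relaxation times of partner and intermediate added. Product took 27.8 % of the flow. Substrate sank to about 1.04 M, still above c_X, and the flow eased to 0.0196 M s⁻¹. Averaging gave 7.88 %.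

Winter multiplied the starting flow by 2, midnight by 1.43, so I chose winter. The same averaging, with substrate falling to 0.583 M, gave 13.8 %.

The forecast said 8 %, winter and 14.8 %, holding that “Partner and intermediate settle quickly into a quasi-steady state”. Its winter figure stood above mine.

The simulation gave 7.78 %, and winter won with 6.2 percentage points against 3 points, reaching 14.0 %.

At 25.0 s this flask held substrate at 67.6 % of its charge, just above c_X at 65.0 %. The crossing formula then gives 0.0980 M of partner, and the flask held 0.0961 M. The neighbour flask read at 1.5 min had passed the handover, with substrate at 0.204 M, less than c_X. There the formula gives 0.165 M of partner, the neighbour held 0.162 M, and its product stood at 23.6 %.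

The constants used here were drawn at random within sensible limits; no experiment stands behind them.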